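(The constants used here are invented; the result is computed.)

Four neighbouring flasks, east, south, north and south-east, share one charge of substrate and coupling partner and differ in the charge of free catalyst.

    substrate + coupling partner ⇌ target (K1 = 21 L mol⁻¹, k1 = 6.9 L mol⁻¹ min⁻¹)
    substrate + coupling partner ⇌ isomer of the product (K2 = 600 L mol⁻¹, k2 = 2.4 L mol⁻¹ min⁻¹)
    target + free catalyst ⇌ isomer of the product + free catalyst, rate k3*[free catalyst]*[target] forward; the back reaction follows from the equilibrium constant (k3 = 190 L mol⁻¹ min⁻¹)
    free catalyst → spent catalyst (k4 = 2.4 min⁻¹)

the same everywhere: substrate 0.020 M; coupling partner 0.0500 M; time 4.0 min

| run | free catalyst |
|---|---|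
| east | 0.60 mM |
| south | 2.0 mM |
| north | 5.0 mM |
| south-east | 15 mM |

- "hardly changes" means that all values lie within two and a half points (for a concentration: within two and a half percent of the largest)
- run time (east): 4.0 min

- amount of target at the end, in percent of the substrate charged for east, south, north, south-east, in this order
- the shape of the row from first to last (falls all the way / rises, then falls / rises all the way / falls, then rises / hardly changes)

The uncatalysed steps both start at once, and step 1 has the larger rate constant while step 2 has the larger equilibrium constant, so target is the kinetic product and the isomer of the product the thermodynamic one. Step 3 drains target into the isomer, with a time constant, reckoned at the starting c(free catalyst), of 8.77 min in east and 0.351 min in south-east. But step 4 gives free catalyst a lifetime of 0.417 min, and the run lasts 9.60 such lifetimes, so by first-order decay 0.00677% of the free catalyst remains at the end and step 3 is an affair of the opening minutes.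

The ratio of the two time constants is 1.19 in south-east and 0.0475 in east. This number, k3 times the starting c(free catalyst) over k4, is the catalyst dose: the target lifetimes that a charge of catalyst delivers before it dies. In one catalyst lifetime, step 1 at its starting rate makes 14.4% of the substrate charged into target, and the dose times this share estimates what the catalyst diverts: 0.683% in east and 17.1% in south-east. Both figures take target to grow at its starting rate and to suffer no depletion. This reckoning gives no row of target, but it commits to the order: the dose rises with the charge, so the row falls all the way.

The forecast gives 34.2%, 33.7%, 32.8% and 30.6%, a row that falls all the way, on the ground that “The catalyst dies within about a minute, mostly before much target has formed”.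

The flasks give 34.1%, 33.5%, 32.4% and 29.5%, a row that falls all the way. In east, the half-life of substrate by the forward rate of step 1 alone reads 2.2 min at 0.681 min, longer than the catalyst lifetime of 0.417 min, and 94.4% of the catalyst there is spent by 1.20 min. South-east, with a dose of 1.19 against 0.0475 in east, ends with 31.9% of the substrate charged as isomer of the product against 24.3% in east, a gap of 7.6 percentage points, smaller than the estimated 16 points.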